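The strategy rests on ring B. The C6 acetate is treated as the Baeyer–Villiger product of a C6 acetyl group. This makes C5=C6 an acyl-activated dienophile, linked through C4–C3–C2–C1 to a C7=C8–C9=C10 diene whose C8 oxygen later becomes the carbinol.
Key disconnection: C5–C10 and C6–C7 are formed in one intramolecular Diels–Alder reaction of an (E,Z)-trienimide. Rings A and B form together, cis-fused, and C5, C6 and C10 are set in that step.
After the cycloaddition: C9–C11 (Mukaiyama–Michael addition to but-3-en-2-one), C8–C17 (methyltitanium addition), C13=C14 (Horner–Wadsworth–Emmons), then C6 acyl to acetyl to acetate.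
Before it: methyl isobutyrate (C4, C5, C18, C19) is alkylated with the pentynyl halide (C1–C3, C10, C9). C8 comes from a chloroformate, C20 from a syn methylcupration (Z), C7 from MeMgBr, and C6 with the auxiliary from an olefination.

Key step: step 12

Remark: labdane numbering is used (ring A C1–C5 and C10, ring B C5–C10, C17 on C8, C20 on C10). The given SMILES is read as (5S,6S,8S,9S,10R,13E), a cis-decalin with H5, C20, the C6 oxygen, C17 and C11 on one face and the C8 hydroxyl on the other, and this isomer is the one made.

Step 1
Reactants: 1 5-chloropent-1-yne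
Product: 2 5-iodopent-1-yne
Conditions: NaI, acetone, reflux
Reagents that add atoms: sodium iodide, [Na+].[I-]
Why: Finkelstein exchange, driven by precipitation of NaCl from acetone, replaces a chloride that is too slow for an ester enolate with the much better iodide leaving group.

Step 2
Reactants: 3 methyl isobutyrate; 2 5-iodopent-1-yne
Product: 5 methyl 2,2-dimethylhept-6-ynoate, via lithium enolate 4 (not isolated)
Conditions: LiN(i-Pr)2, THF, −78 °C; then 2, DMPU, −78 °C to rt
Reagents that add atoms: none
Why: Enolate alkylation (SN2): the fully substituted lithium enolate should displace the primary iodide faster than it exchanges a proton with the terminal alkyne, and the product has no α-hydrogen left, so C4 with its two methyl groups is built without over-alkylation.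

Step 3
Reactants: 5 methyl 2,2-dimethylhept-6-ynoate
Product: 7 dimethyl 7,7-dimethyloct-2-ynedioate, via lithium acetylide 6 (not isolated)
Conditions: LiN(i-Pr)2, THF, −78 °C; ClCO2Me
Reagents that add atoms: methyl chloroformate, COC(=O)Cl
Why: Acylation of a lithium acetylide by a chloroformate installs C8 as an alkynoate, and the amide base can neither attack nor enolise the neopentyl-type ester.

Step 4
Reactants: 7 dimethyl 7,7-dimethyloct-2-ynedioate
Product: 9 dimethyl (2Z)-3,7,7-trimethyloct-2-enedioate, via alkenylcuprate 8 (not isolated)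
Conditions: Me2CuLi (CuI, MeLi), THF, −78 °C; MeOH, −78 °C
Reagents that add atoms: lithium dimethylcuprate, [Li+].C[Cu-]C
Why: Syn carbocupration of the alkynoate (cuprate conjugate addition) puts the new methyl group (C20) and copper on the same side, and protonation of the configurationally stable alkenylcuprate at −78 °C with retention leaves the chain cis to the ester, which is the Z geometry the cycloaddition needs.

Step 5
Reactants: 9 dimethyl (2Z)-3,7,7-trimethyloct-2-enedioate
Product: 10 (2Z)-3,7,7-trimethyloct-2-ene-1,8-diol
Conditions: i-Bu2AlH (5 equiv), CH2Cl2, −78 to 0 °C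
Reagents that add atoms: none
Why: Aluminium hydride reduction takes both esters to primary alcohols in the 1,2 sense without isomerising the trisubstituted alkene, which converts two similar esters into an allylic and a neopentyl alcohol that can be told apart.

Step 6
Reactants: 10 (2Z)-3,7,7-trimethyloct-2-ene-1,8-diol
Product: 11 (2Z)-8-hydroxy-3,7,7-trimethyloct-2-enal
Conditions: MnO2, CH2Cl2, rt
Reagents that add atoms: none
Why: Chemoselective allylic oxidation: MnO2 attacks only the allylic alcohol under neutral conditions that should keep the Z geometry.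

Step 7
Reactants: 11 (2Z)-8-hydroxy-3,7,7-trimethyloct-2-enal
Product: 12 (3Z)-4,8,8-trimethylnon-3-ene-2,9-diol (racemic at C2 of the chain)
Conditions: MeMgBr (2.2 equiv), THF, −78 °C
Reagents that add atoms: methylmagnesium bromide, C[Mg]Br
Why: Grignard 1,2-addition to the β,β-disubstituted enal brings in C7, with one further equivalent spent on the free hydroxyl group, and the new carbinol centre needs no control because the next step removes it.

Step 8
Reactants: 12 (3Z)-4,8,8-trimethylnon-3-ene-2,9-diol
Product: 13 (6Z)-2,2,6-trimethyl-8-oxonon-6-enal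
Conditions: Dess–Martin periodinane, pyridine, CH2Cl2, 0 °C to rt
Reagents that add atoms: none
Why: Dess–Martin oxidation converts the secondary allylic and the neopentyl primary alcohol in one operation into the Z enone and the aldehyde, and the pyridine buffer protects the acid-sensitive Z enone.

Step 9
Reactants: 14 diethylphosphonoacetic acid; 15 (S)-4-benzyloxazolidin-2-one
Product: 17 diethyl {2-[(4S)-4-benzyl-2-oxo-1,3-oxazolidin-3-yl]-2-oxoethyl}phosphonate, via mixed pivalic anhydride 16 (not isolated)
Conditions: t-BuCOCl, Et3N, THF, −20 °C; then 15, LiCl, rt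
Reagents that add atoms: none
Why: Mixed-anhydride N-acylation: LiCl makes the oxazolidinone N–H acidic enough for Et3N, and the nitrogen attacks the less hindered carbonyl of the anhydride without touching the stereocentre.

Step 10
Reactants: 13 (6Z)-2,2,6-trimethyl-8-oxonon-6-enal; 17 phosphonate imide
Product: 18 (4S)-4-benzyl-3-[(2E,8Z)-4,4,8-trimethyl-10-oxoundeca-2,8-dienoyl]-1,3-oxazolidin-2-one
Conditions: LiCl, i-Pr2NEt, MeCN, rt
Reagents that add atoms: none
Why: Horner–Wadsworth–Emmons olefination in its LiCl and tertiary amine variant is mild enough to spare the Z enone, selects the aldehyde over the ketone, and should give the E enimide as expected for a stabilised phosphonate and an α-quaternary aldehyde.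

Step 11
Reactants: 18 keto dienimide
Product: 19 (4S)-4-benzyl-3-[(2E,8Z)-10-(tert-butyldimethylsilyloxy)-4,4,8-trimethylundeca-2,8,10-trienoyl]-1,3-oxazolidin-2-one
Conditions: TBSOTf, Et3N, CH2Cl2, −78 to 0 °C
Reagents that add atoms: tert-butyldimethylsilyl triflate, CC(C)(C)[Si](C)(C)OS(=O)(=O)C(F)(F)F
Why: Soft enolisation (O-silylation of the enone, then loss of a C7 proton to Et3N) gives the cross-conjugated 2-silyloxy diene without a strong base that would attack the imide, the imide cannot enolise because C4 is quaternary, and the low temperature limits γ-deprotonation and Z to E drift.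

Step 12
Reactants: 19 (E,Z)-silyloxy trienimide
Product: 20 (4S)-4-benzyl-3-{[(1S,4aR,8aS)-3-(tert-butyldimethylsilyloxy)-4a,8,8-trimethyl-1,2,4a,5,6,7,8,8a-octahydronaphthalen-1-yl]carbonyl}-1,3-oxazolidin-2-one, the cis-fused (5S,6S,10R) adduct
Conditions: Me2AlCl (1.5 equiv), CH2Cl2, −78 to −20 °C
Reagents that add atoms: none
Why: More than one equivalent of Me2AlCl binds both imide carbonyls in a cationic chelate, holds the enoyl unit s-cis and lowers its LUMO, so the tethered 2-silyloxy diene can add in a concerted but asynchronous suprafacial [4+2] process at a temperature where the [1,5]-hydrogen shift of Z dienes is frozen and where the Al–CH3 bonds destroy adventitious HCl before it cleaves the enol silane. The closest known reaction types are the Me2AlCl-promoted intramolecular Diels–Alder reaction of N-enoyl oxazolidinone deca-2,7,9-trienimides and the intramolecular Diels–Alder reaction of Z dienes, which gives cis-fused bicycles only. Ring A (C1–C5, C10) closes as the six-membered tether ring through C5–C10 and ring B (C5–C10) as the new cyclohexene through C6–C7, which is the fused type 1 mode. C6 and C5 are set by the auxiliary, whose benzyl group covers one face of the chelated dienophile so that the diene bonds to the Si face of C6, and by the E geometry, which keeps C4 and the acyl group trans; C10 is set by the Z geometry, because a tether standing inside at C10 can reach C5 only when C4 is exo and the acyl group endo, which puts C20, H5 and the acyl group on one face. The step needs regioselectivity against its own electronics, since the silyloxy group raises the diene HOMO but places the larger coefficient on C7 while the imide places the larger LUMO coefficient on C5, and the four-carbon tether secures the C5–C10/C6–C7 pairing because it cannot span the bridged alternative. The geminal methyl groups on C4 favour the folded rotamer and the bulky C8 substituent destabilises the s-trans diene, which offsets part of the strain of the s-cis form with C1 inside.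

Step 13
Reactants: 20 cis-fused adduct
Product: 21 S-ethyl (1S,4aR,8aS)-3-(tert-butyldimethylsilyloxy)-4a,8,8-trimethyl-1,2,4a,5,6,7,8,8a-octahydronaphthalene-1-carbothioate
Conditions: EtSH, n-BuLi, THF, 0 °C
Reagents that add atoms: ethanethiol (as LiSEt), CCS
Why: Acyl transfer to a thiolate: the small, weakly basic and highly nucleophilic LiSEt attacks the exocyclic carbonyl even of a hindered imide, frees the auxiliary for reuse, leaves the enol silane and the C6 centre alone, and gives an acyl group that a cuprate can later turn into a methyl ketone.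

Step 14
Reactants: 21 thioester enol silane; 22 but-3-en-2-one
Product: 23 S-ethyl (1S,4S,4aR,8aS)-4-[3-(tert-butyldimethylsilyloxy)but-2-enyl]-4a,8,8-trimethyl-3-oxodecahydronaphthalene-1-carbothioate (enol silane as an E/Z mixture)
Conditions: 22 (2 equiv), Tf2NH (5 mol %), CH2Cl2, −78 °C; Et3N quench
Reagents that add atoms: none
Why: Mukaiyama–Michael addition under silyl triflimide catalysis moves the silyl group from O8 to O13, so C8 emerges as a free ketone while C13 stays masked, and C9 is set kinetically (9S) because the silylated enone reaches C9 on the convex face that carries H5 and C20, anti to the pseudoaxial C1 and along the axial trajectory that leads directly to the chair.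

Step 15
Reactants: 23 keto enol silane
Product: 25 S-ethyl (1S,3S,4S,4aR,8aS)-3-hydroxy-3,4a,8,8-tetramethyl-4-(3-oxobutyl)decahydronaphthalene-1-carbothioate, via tertiary alcohol enol silane 24 (not isolated)
Conditions: CH3TiCl3 (MeLi, TiCl4), Et2O, −78 to −20 °C; then 1 M HCl, THF, 0 °C
Reagents that add atoms: methyltitanium trichloride, C[Ti](Cl)(Cl)Cl
Why: Organotitanium carbonyl addition is non-basic, so the epimerisable C9 centre holds, and it selects the ketone over the thioester; the methyl group should enter C8 on the convex face along the equatorial path because the axial path is closed by the axial C1, which gives equatorial C17 and axial OH (8S), and the acid quench then hydrolyses the enol silane to the C13 methyl ketone.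

Step 16
Reactants: 14 diethylphosphonoacetic acid; 26 2-(trimethylsilyl)ethanol
Product: 27 2-(trimethylsilyl)ethyl 2-(diethoxyphosphoryl)acetate
Conditions: DCC, DMAP (cat.), CH2Cl2, 0 °C to rt
Reagents that add atoms: none
Why: Steglich esterification gives a phosphonate whose ester group carries no alkene that the later cuprate or peracid could attack and that fluoride removes without acid or base.

Step 17
Reactants: 25 hydroxy ketone; 27 silylethyl phosphonate
Product: 29 S-ethyl (1S,3S,4S,4aR,8aS)-3-hydroxy-3,4a,8,8-tetramethyl-4-{(3E)-3-methyl-5-oxo-5-[2-(trimethylsilyl)ethoxy]pent-3-enyl}decahydronaphthalene-1-carbothioate, via sodium phosphonate 28 (not isolated)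
Conditions: 27, NaH, THF, 0 °C; then 25, 0 °C to rt
Reagents that add atoms: none
Why: Horner–Wadsworth–Emmons olefination now meets a single ketone with no epimerisable centre beside it, the stabilised anion is too weak to deprotonate the tertiary alcohol or to be acylated by the hindered thioester, and the E enoate should predominate, with the minor Z isomer removed by chromatography.

Step 18
Reactants: 29 thioester enoate
Product: 30 2-(trimethylsilyl)ethyl (2E)-5-[(1S,2S,4S,4aS,8aR)-4-acetyl-2-hydroxy-2,5,5,8a-tetramethyldecahydronaphthalen-1-yl]-3-methylpent-2-enoate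
Conditions: Me2CuLi (CuI, MeLi; excess), Et2O, −78 to −30 °C
Reagents that add atoms: lithium dimethylcuprate, [Li+].C[Cu-]C
Why: Ketone synthesis from a thioester and a cuprate stops at the methyl ketone, the β,β-disubstituted enoate is inert to the unactivated cuprate, one equivalent is spent on the hydroxyl group, and the equatorial C6 acyl group is already the more stable epimer.

Step 19
Reactants: 30 C6 methyl ketone
Product: 31 2-(trimethylsilyl)ethyl (2E)-5-[(1S,2S,4S,4aS,8aR)-4-acetoxy-2-hydroxy-2,5,5,8a-tetramethyldecahydronaphthalen-1-yl]-3-methylpent-2-enoate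
Conditions: mCPBA, CH2Cl2, rt, dark
Reagents that add atoms: 3-chloroperbenzoic acid, O=C(OO)c1cccc(Cl)c1
Why: Baeyer–Villiger oxidation: the secondary C6 migrates in preference to methyl and with retention of configuration, while the electron-poor trisubstituted enoate is not epoxidised by the peracid at room temperature.

Step 20
Reactants: 31 silylethyl ester
Product: 32 (2E)-5-[(1S,2S,4S,4aS,8aR)-4-acetoxy-2-hydroxy-2,5,5,8a-tetramethyldecahydronaphthalen-1-yl]-3-methylpent-2-enoic acid (target)
Conditions: Bu4NF, THF, 0 °C to rt; then 0.5 M HCl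
Reagents that add atoms: none
Why: Fluoride-induced fragmentation of the 2-silylethyl ester releases the carboxylate together with ethene and the silyl fluoride under conditions that leave the hindered acetate, the tertiary alcohol and the E alkene untouched.

Compound list
1 | 5-chloropent-1-yne | C#CCCCCl | starting material
2 | 5-iodopent-1-yne | C#CCCCI | intermediate
3 | methyl isobutyrate | CC(C)C(=O)OC | starting material
4 | lithium enolate of methyl isobutyrate | [Li+].[O-]C(OC)=C(C)C | intermediate
5 | methyl 2,2-dimethylhept-6-ynoate | C#CCCCC(C)(C)C(=O)OC | intermediate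
6 | lithium acetylide of 5 | [Li+].[C-]#CCCCC(C)(C)C(=O)OC | intermediate
7 | dimethyl 7,7-dimethyloct-2-ynedioate | COC(=O)C#CCCCC(C)(C)C(=O)OC | intermediate
8 | lithium alkenyl(methyl)cuprate, CH3 and Cu cis | [Li+].COC(=O)/C([Cu-]C)=C(/C)CCCC(C)(C)C(=O)OC | intermediate
9 | dimethyl (2Z)-3,7,7-trimethyloct-2-enedioate | COC(=O)/C=C(/C)CCCC(C)(C)C(=O)OC | intermediate
10 | (2Z)-3,7,7-trimethyloct-2-ene-1,8-diol | OC/C=C(/C)CCCC(C)(C)CO | intermediate
11 | (2Z)-8-hydroxy-3,7,7-trimethyloct-2-enal | O=C/C=C(/C)CCCC(C)(C)CO | intermediate
12 | (3Z)-4,8,8-trimethylnon-3-ene-2,9-diol, racemic carbinol | CC(O)/C=C(/C)CCCC(C)(C)CO | intermediate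
13 | (6Z)-2,2,6-trimethyl-8-oxonon-6-enal | O=CC(C)(C)CCC/C(C)=C\C(C)=O | intermediate
14 | diethylphosphonoacetic acid | CCOP(=O)(CC(=O)O)OCC | starting material
15 | (S)-4-benzyloxazolidin-2-one | O=C1N[C@@H](Cc2ccccc2)CO1 | starting material
16 | diethylphosphonoacetic pivalic anhydride | CCOP(=O)(CC(=O)OC(=O)C(C)(C)C)OCC | intermediate
17 | diethyl {2-[(4S)-4-benzyl-2-oxo-1,3-oxazolidin-3-yl]-2-oxoethyl}phosphonate | CCOP(=O)(CC(=O)N1[C@@H](Cc2ccccc2)COC1=O)OCC | intermediate
18 | (2E,8Z)-keto dienimide | O=C(/C=C/C(C)(C)CCC/C(C)=C\C(C)=O)N1[C@@H](Cc2ccccc2)COC1=O | intermediate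
19 | (2E,8Z)-10-silyloxy trienimide, precursor of the key step | O=C(/C=C/C(C)(C)CCC/C(C)=C\C(O[Si](C)(C)C(C)(C)C)=C)N1[C@@H](Cc2ccccc2)COC1=O | intermediate
20 | cis-fused (5S,6S,10R) 6-acyl decalin enol silane, product of the key step | O=C(N3[C@@H](Cc4ccccc4)COC3=O)[C@H]1CC(O[Si](C)(C)C(C)(C)C)=C[C@]2(C)CCCC(C)(C)[C@H]12 | intermediate
21 | (5S,6S,10R) S-ethyl thioester enol silane | CCSC(=O)[C@H]1CC(O[Si](C)(C)C(C)(C)C)=C[C@]2(C)CCCC(C)(C)[C@H]12 | intermediate
22 | but-3-en-2-one | CC(=O)C=C | starting material
23 | (5S,6S,9S,10R) C8 ketone with C12=C13 enol silane (E/Z mixture) | CCSC(=O)[C@H]1CC(=O)[C@@H](CC=C(C)O[Si](C)(C)C(C)(C)C)[C@]2(C)CCCC(C)(C)[C@H]12 | intermediate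
24 | (5S,6S,8S,9S,10R) C8 tertiary alcohol with C12=C13 enol silane | CCSC(=O)[C@H]1C[C@](C)(O)[C@@H](CC=C(C)O[Si](C)(C)C(C)(C)C)[C@]2(C)CCCC(C)(C)[C@H]12 | intermediate
25 | (5S,6S,8S,9S,10R) 8-hydroxy 13-ketone thioester | CCSC(=O)[C@H]1C[C@](C)(O)[C@@H](CCC(C)=O)[C@]2(C)CCCC(C)(C)[C@H]12 | intermediate
26 | 2-(trimethylsilyl)ethanol | C[Si](C)(C)CCO | starting material
27 | 2-(trimethylsilyl)ethyl 2-(diethoxyphosphoryl)acetate | CCOP(=O)(CC(=O)OCC[Si](C)(C)C)OCC | intermediate
28 | sodium salt of 27 | [Na+].CCOP(=O)(OCC)[CH-]C(=O)OCC[Si](C)(C)C | intermediate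
29 | (13E) enoate thioester | CCSC(=O)[C@H]1C[C@](C)(O)[C@@H](CC/C(C)=C/C(=O)OCC[Si](C)(C)C)[C@]2(C)CCCC(C)(C)[C@H]12 | intermediate
30 | C6 acetyl enoate | CC(=O)[C@H]1C[C@](C)(O)[C@@H](CC/C(C)=C/C(=O)OCC[Si](C)(C)C)[C@]2(C)CCCC(C)(C)[C@H]12 | intermediate
31 | C6 acetoxy silylethyl ester | CC(=O)O[C@H]1C[C@](C)(O)[C@@H](CC/C(C)=C/C(=O)OCC[Si](C)(C)C)[C@]2(C)CCCC(C)(C)[C@H]12 | intermediate
32 | CNP0221670.1, (5S,6S,8S,9S,10R,13E)-6-acetoxy-8-hydroxylabd-13-en-15-oic acid | CC(=O)O[C@H]1C[C@](C)(O)[C@@H](CC/C(C)=C/C(=O)O)[C@]2(C)CCCC(C)(C)[C@H]12 | target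

Total step count: 20
Longest linear sequence: 18 steps (1–8, 10–15, 17–20). Steps 9 and 16 are side branches.

Steps most likely to fail

Step 12. Three factors work against the cycloaddition:
- the s-cis rotamer with C1 inside is strained;
- quaternary C10 must form next to the neopentyl C5;
- the orbital pairing is the electronically unfavourable one.

The reaction may therefore be slower than Lewis-acid-induced loss of the enol silane, Z to E drift of the diene, or intermolecular Mukaiyama–Michael oligomerisation. The fallback takes C20 out of the cycloaddition and sets out from 5. Deprotonation with LiN(i-Pr)2 and addition to acetaldehyde should give methyl 8-hydroxy-2,2-dimethylnon-6-ynoate F1. LiAlH4 in refluxing THF reduces the ester and trans-reduces the propargylic alcohol to (3E)-8,8-dimethylnon-3-ene-2,9-diol F2. Dess–Martin oxidation gives (6E)-2,2-dimethyl-8-oxonon-6-enal F3. Olefination with 17 as in step 10 gives the (2E,8E)-keto dienimide F4, and TBSOTf/Et3N gives the (2E,8E)-silyloxy trienimide F5, whose diene terminus is only monosubstituted. Me2AlCl should then give the trans-fused (5S,6S,10S) adduct F6, with C5 and C6 set as in 20. Saegusa–Ito oxidation with Pd(OAc)2 in MeCN erases C10 and gives the (5S,6S) Δ9(10)-8-enone imide F7. Conjugate addition of Me2CuLi, followed by trapping of the enolate with TBSCl/HMPA, places C20 on the face that carries H5. This is the usual cis-decalone outcome for octalones, and here the axial C4 methyl group reinforces it by blocking the other face. The Δ8(9) enol silane is regenerated, so the fallback comes back to the route at 20.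

Step 14. C9 is a neopentyl carbon, so the addition may be slower than polymerisation of the enone. The kinetically formed axial C9 substituent may also drift to the equatorial epimer through enolisation of the free C8 ketone. The fallback replaces conjugate addition by SN2 alkylation of a metal-free enolate and sets out from 21. (Me2N)3S Me3SiF2 in THF unmasks the C8–C9 enolate regiospecifically. Alkylation with 2-(2-iodoethyl)-2-methyl-1,3-dioxolane on the same convex face should give the (5S,6S,9S,10R) C8 ketone C13 dioxolane F8. CH3Ti(OiPr)3, which leaves the ketal alone, gives the (8S) tertiary alcohol C13 dioxolane F9. Pyridinium tosylate in wet acetone removes the ketal, so the fallback comes back at 25.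

Step 15. Both faces of the C8 ketone are encumbered, by the axial C1 on one side and by the axial C11 chain on the other. The addition may therefore be slow, facial selectivity may be poor, or the tertiary titanium alkoxide may ionise. The fallback delivers C17 as a methylene group under thermodynamic control and sets out from 23. A Corey–Chaykovsky reaction with dimethylsulfoxonium methylide (Me3S(O)I, NaH, DMSO–THF) adds reversibly and should close to the (8S) spiro-epoxide F10, with the CH2 equatorial and the oxygen axial. MgI2 in Et2O opens it at the primary carbon to the (8S) iodohydrin F11. Bu3SnH/AIBN removes the iodine without touching the thioester or the enol silane, so the fallback comes back at 24, which is hydrolysed to 25 as in step 15.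

Further compounds
F1 | step 12 | methyl 8-hydroxy-2,2-dimethylnon-6-ynoate | COC(=O)C(C)(C)CCCC#CC(C)O
F2 | step 12 | (3E)-8,8-dimethylnon-3-ene-2,9-diol | CC(O)/C=C/CCCC(C)(C)CO
F3 | step 12 | (6E)-2,2-dimethyl-8-oxonon-6-enal | O=CC(C)(C)CCC/C=C/C(C)=O
F4 | step 12 | (4S)-4-benzyl-3-[(2E,8E)-4,4-dimethyl-10-oxoundeca-2,8-dienoyl]-1,3-oxazolidin-2-one | O=C(/C=C/C(C)(C)CCC/C=C/C(C)=O)N1[C@@H](Cc2ccccc2)COC1=O
F5 | step 12 | (4S)-4-benzyl-3-[(2E,8E)-10-(tert-butyldimethylsilyloxy)-4,4-dimethylundeca-2,8,10-trienoyl]-1,3-oxazolidin-2-one | O=C(/C=C/C(C)(C)CCC/C=C/C(O[Si](C)(C)C(C)(C)C)=C)N1[C@@H](Cc2ccccc2)COC1=O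
F6 | step 12 | trans-fused (5S,6S,10S) 20-nor adduct | O=C(N3[C@@H](Cc4ccccc4)COC3=O)[C@H]1CC(O[Si](C)(C)C(C)(C)C)=C[C@H]2CCCC(C)(C)[C@H]12
F7 | step 12 | (5S,6S) Δ9(10)-8-enone imide | O=C(N3[C@@H](Cc4ccccc4)COC3=O)[C@H]1CC(=O)C=C2CCCC(C)(C)[C@H]12
F8 | step 14 | (5S,6S,9S,10R) C8 ketone C13 dioxolane thioester | CCSC(=O)[C@H]1CC(=O)[C@@H](CCC3(C)OCCO3)[C@]2(C)CCCC(C)(C)[C@H]12
F9 | step 14 | (5S,6S,8S,9S,10R) C8 tertiary alcohol C13 dioxolane thioester | CCSC(=O)[C@H]1C[C@](C)(O)[C@@H](CCC3(C)OCCO3)[C@]2(C)CCCC(C)(C)[C@H]12
F10 | step 15 | (8S) C8 spiro-epoxide, oxygen axial | CCSC(=O)[C@H]1C[C@@]3(CO3)[C@@H](CC=C(C)O[Si](C)(C)C(C)(C)C)[C@]2(C)CCCC(C)(C)[C@H]12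
F11 | step 15 | (8S) C17 iodohydrin | CCSC(=O)[C@H]1C[C@](CI)(O)[C@@H](CC=C(C)O[Si](C)(C)C(C)(C)C)[C@]2(C)CCCC(C)(C)[C@H]12
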